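**Assumption:** the target has no stereocentre or other stereogenic element (it is achiral), so no stereocontrol is needed. Ring letters: A = central 1,3,5-trioxygenated ring, C = inner 1,2,3,5-tetraoxygenated ring, B and D = the two terminal 2,4,6-trihydroxyphenyl rings.

## Retrosynthetic overview

1. Target 15 ⇐ tri-O-methyl ether 14 (BBr3) ⇐ tetraester 12 (saponification and decarboxylation).
2. Key disconnection: rings B and D of 12 are each cut at two ring C–C bonds, giving bis(aryloxymalonate) 9 plus two diethyl acetonedicarboxylate units (intermolecular Claisen C-acylation, then Dieckmann closure and aromatisation). The two hindered aryl–O bonds are thus made as simple phenol O-alkylations with chloromalonate.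
3. 9 ⇐ bis-phenol 7 ⇐ aldehyde 4 (Baeyer–Villiger turns CHO into OH; hydrogenolysis frees the second OH).
4. 4 ⇐ Ullmann C–O coupling of a 3-bromo-5-methoxyphenol benzyl ether (ring A) with syringaldehyde (ring C).
5. Ring order: A and C are bought as aromatics; B and D are built last, both in the same operation.

## Route

Step 1
Reactants: 1 3-bromo-5-methoxyphenol
Product: 2 1-(benzyloxy)-3-bromo-5-methoxybenzene
Conditions: BnBr, K2CO3, DMF, rt to 60 °C
Reagents that add atoms: benzyl bromide, BrCc1ccccc1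
Why: Williamson ether synthesis (SN2 of the phenoxide on a benzylic bromide) masks the oxygen that will later carry ring B; no stereocentre is formed.

Step 2
Reactants: 2 1-(benzyloxy)-3-bromo-5-methoxybenzene; 3 syringaldehyde (4-hydroxy-3,5-dimethoxybenzaldehyde)
Product: 4 4-[3-(benzyloxy)-5-methoxyphenoxy]-3,5-dimethoxybenzaldehyde
Conditions: CuI (10 mol%), picolinic acid (20 mol%), K3PO4, DMSO, 100 °C, Ar
Reagents that add atoms: none
Why: Ullmann-type Cu(I)-catalysed C–O coupling, in which the picolinate-ligated copper system joins 2,6-disubstituted phenoxides to unhindered aryl bromides and the non-enolisable aldehyde tolerates K3PO4.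

Step 3
Reactants: 4 4-[3-(benzyloxy)-5-methoxyphenoxy]-3,5-dimethoxybenzaldehyde
Product: 6 4-[3-(benzyloxy)-5-methoxyphenoxy]-3,5-dimethoxyphenol, via aryl formate 5 (not isolated)
Conditions: mCPBA (1.2 equiv), CH2Cl2, 0 °C to rt; then K2CO3 (cat.), MeOH, rt
Reagents that add atoms: mCPBA, OOC(=O)c1cccc(Cl)c1
Why: Baeyer–Villiger (Dakin-type) oxidation, in which the electron-rich 4-aryloxy-3,5-dimethoxyphenyl group migrates in the Criegee intermediate in preference to hydrogen and the resulting formate is removed by mild methanolysis.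

Step 4
Reactants: 6 4-[3-(benzyloxy)-5-methoxyphenoxy]-3,5-dimethoxyphenol
Product: 7 3-(4-hydroxy-2,6-dimethoxyphenoxy)-5-methoxyphenol
Conditions: H2 (1 atm), 10% Pd/C, EtOAc/MeOH, rt
Reagents that add atoms: none
Why: Catalytic hydrogenolysis cleaves only the benzyl ether, leaving the aryl methyl ethers and the diaryl ether untouched.

Step 5
Reactants: 7 3-(4-hydroxy-2,6-dimethoxyphenoxy)-5-methoxyphenol; 8 diethyl chloromalonate (2.4 equiv)
Product: 9 diethyl 2-{3-[4-(1,3-diethoxy-1,3-dioxopropan-2-yl)oxy-2,6-dimethoxyphenoxy]-5-methoxyphenoxy}propanedioate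
Conditions: K2CO3, acetone, reflux
Reagents that add atoms: none
Why: Williamson-type SN2 O-alkylation of the two unhindered phenoxides by the α-chloromalonate, where the chloro reagent is chosen over the bromo one to avoid halogen transfer to the electron-rich rings.

Step 6
Reactants: 9 the bis(aryloxymalonate); 10 diethyl 1,3-acetonedicarboxylate (diethyl 3-oxopentanedioate, 3 equiv)
Product: 12 diethyl 5-(4-{3-[3,5-bis(ethoxycarbonyl)-2,4,6-trihydroxyphenoxy]-5-methoxyphenoxy}-3,5-dimethoxyphenoxy)-2,4,6-trihydroxybenzene-1,3-dicarboxylate, via open-chain Claisen adduct 11 (not isolated)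
Conditions: NaOEt (6 equiv), EtOH, reflux; then xylene, 140 °C with EtOH distilled off; aq. HCl work-up
Reagents that add atoms: none
Why: Intermolecular Claisen condensation (the acetonedicarboxylate enolate is C-acylated by a malonate ester carbonyl, forming the key C–C bond) followed by Dieckmann cyclisation, with aromatisation to the phloroglucinol polyanion driving both equilibria and erasing the transient stereocentres of 11.

Step 7
Reactants: 12 the tetraethyl ester
Product: 14 2-{4-[3-methoxy-5-(2,4,6-trihydroxyphenoxy)phenoxy]-3,5-dimethoxyphenoxy}benzene-1,3,5-triol, via tetra-acid 13 (not isolated)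
Conditions: 2 M KOH (aq., degassed), reflux, Ar; then HCl to pH 2, 60 °C
Reagents that add atoms: none
Why: Saponification followed by protodecarboxylation, since 2,4,6-trihydroxybenzoic acids behave as β-keto acids through their keto tautomers and lose CO2 on gentle warming in dilute acid.

Step 8
Reactants: 14 the tri-O-methyl ether
Product: 15 2-[3-hydroxy-5-(2,4,6-trihydroxyphenoxy)phenoxy]-5-(2,4,6-trihydroxyphenoxy)benzene-1,3-diol (target)
Conditions: BBr3 (excess), CH2Cl2, −78 °C to rt; then H2O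
Reagents that add atoms: none
Why: Lewis-acid ether cleavage (bromide attacks the O-methyl carbon of the boron-complexed ether by SN2) removes the three methyl groups, while diaryl ether C–O bonds are not cleaved by BBr3.

## Compound list

1 | 3-bromo-5-methoxyphenol | COc1cc(O)cc(Br)c1 | starting material
2 | 1-(benzyloxy)-3-bromo-5-methoxybenzene | COc1cc(Br)cc(OCc2ccccc2)c1 | intermediate
3 | syringaldehyde (4-hydroxy-3,5-dimethoxybenzaldehyde) | COc1cc(C=O)cc(OC)c1O | starting material
4 | 4-[3-(benzyloxy)-5-methoxyphenoxy]-3,5-dimethoxybenzaldehyde | COc1cc(OCc2ccccc2)cc(Oc2c(OC)cc(C=O)cc2OC)c1 | intermediate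
5 | 4-[3-(benzyloxy)-5-methoxyphenoxy]-3,5-dimethoxyphenyl formate | COc1cc(OCc2ccccc2)cc(Oc2c(OC)cc(OC=O)cc2OC)c1 | intermediate (not isolated)
6 | 4-[3-(benzyloxy)-5-methoxyphenoxy]-3,5-dimethoxyphenol | COc1cc(OCc2ccccc2)cc(Oc2c(OC)cc(O)cc2OC)c1 | intermediate
7 | 3-(4-hydroxy-2,6-dimethoxyphenoxy)-5-methoxyphenol | COc1cc(O)cc(Oc2c(OC)cc(O)cc2OC)c1 | intermediate
8 | diethyl chloromalonate | CCOC(=O)C(Cl)C(=O)OCC | starting material
9 | diethyl 2-{3-[4-(1,3-diethoxy-1,3-dioxopropan-2-yl)oxy-2,6-dimethoxyphenoxy]-5-methoxyphenoxy}propanedioate | COc1cc(OC(C(=O)OCC)C(=O)OCC)cc(Oc2c(OC)cc(OC(C(=O)OCC)C(=O)OCC)cc2OC)c1 | intermediate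
10 | diethyl 1,3-acetonedicarboxylate (diethyl 3-oxopentanedioate) | CCOC(=O)CC(=O)CC(=O)OCC | starting material
11 | open-chain Claisen adduct: each ArO–CH(CO2Et)– unit of 9 acylated onto C2 of one diethyl 3-oxopentanedioate, giving two ArO–CH(CO2Et)–CO–CH(CO2Et)–CO–CH2–CO2Et arms (tautomer/diastereomer mixture, configuration undefined) | COc1cc(OC(C(=O)OCC)C(=O)C(C(=O)OCC)C(=O)CC(=O)OCC)cc(Oc2c(OC)cc(OC(C(=O)OCC)C(=O)C(C(=O)OCC)C(=O)CC(=O)OCC)cc2OC)c1 | intermediate (not isolated)
12 | diethyl 5-(4-{3-[3,5-bis(ethoxycarbonyl)-2,4,6-trihydroxyphenoxy]-5-methoxyphenoxy}-3,5-dimethoxyphenoxy)-2,4,6-trihydroxybenzene-1,3-dicarboxylate | COc1cc(Oc2c(O)c(C(=O)OCC)c(O)c(C(=O)OCC)c2O)cc(Oc2c(OC)cc(Oc3c(O)c(C(=O)OCC)c(O)c(C(=O)OCC)c3O)cc2OC)c1 | intermediate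
13 | 5-(4-{3-[3,5-dicarboxy-2,4,6-trihydroxyphenoxy]-5-methoxyphenoxy}-3,5-dimethoxyphenoxy)-2,4,6-trihydroxybenzene-1,3-dicarboxylic acid | COc1cc(Oc2c(O)c(C(=O)O)c(O)c(C(=O)O)c2O)cc(Oc2c(OC)cc(Oc3c(O)c(C(=O)O)c(O)c(C(=O)O)c3O)cc2OC)c1 | intermediate (not isolated)
14 | 2-{4-[3-methoxy-5-(2,4,6-trihydroxyphenoxy)phenoxy]-3,5-dimethoxyphenoxy}benzene-1,3,5-triol | COc1cc(Oc2c(O)cc(O)cc2O)cc(Oc2c(OC)cc(Oc3c(O)cc(O)cc3O)cc2OC)c1 | intermediate
15 | 2-[3-hydroxy-5-(2,4,6-trihydroxyphenoxy)phenoxy]-5-(2,4,6-trihydroxyphenoxy)benzene-1,3-diol | Oc1cc(Oc2c(O)cc(O)cc2O)cc(Oc2c(O)cc(Oc3c(O)cc(O)cc3O)cc2O)c1 | target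

## Summary and risks

Total step count: 8. Longest linear sequence: 8 steps (1 to 15).

**Most likely to fail, 1: step 6 (double Claisen/Dieckmann annulation).** A 2-aryloxymalonate is a less reactive bis-electrophile than malonate itself, and O-cyclisation to pyrones or self-condensation of 10 can compete; this pairing is an extrapolation from the unsubstituted malonate case. The fallback sets out from 7 and comes back at 14. Compound 7 is O-alkylated with ethyl bromoacetate (K2CO3, acetone) to ethyl 2-{3-[4-(2-ethoxy-2-oxoethoxy)-2,6-dimethoxyphenoxy]-5-methoxyphenoxy}acetate F1. Both ester groups of F1 then acylate the γ-carbon of the ethyl acetoacetate dianion (NaH then n-BuLi, THF, 0 °C; an intermolecular Claisen condensation) to give ethyl 6-{3-[4-(6-ethoxy-2,4,6-trioxohexyloxy)-2,6-dimethoxyphenoxy]-5-methoxyphenoxy}-3,5-dioxohexanoate F2. Intramolecular Claisen closure of the aryloxy-bearing C6 onto the ester (excess LiHMDS in THF, or NaOEt in hot xylene) then aromatises both arms. This gives the ester-free rings B and D and so arrives directly at 14, bypassing 9, 12 and step 7.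

**Most likely to fail, 2: step 2 (Ullmann coupling).** The phenol is both hindered and deactivated by the para-formyl group. The fallback sets out from 2 and comes back at 4. Bromine–lithium exchange on 2 (n-BuLi, THF, −78 °C), quench with B(OiPr)3 and aqueous acid gives [3-(benzyloxy)-5-methoxyphenyl]boronic acid F3. Oxidative Chan–Lam coupling of F3 with syringaldehyde 3 (Cu(OAc)2, pyridine, 4 Å sieves, air, CH2Cl2, rt) gives 4 at room temperature by a Cu(II)/Cu(III) manifold that does not need an aryl halide.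

**Most likely to fail, 3: step 8 (global demethylation).** The heptaphenol 14 is poorly soluble in CH2Cl2, and the two methoxy groups flanking the diaryl ether are hindered. The fallback sets out from 12 and comes back at 15, reversing the order of the last two operations. The CH2Cl2-soluble, internally hydrogen-bonded tetraester 12 is demethylated first with BBr3 to diethyl 5-(4-{3-[3,5-bis(ethoxycarbonyl)-2,4,6-trihydroxyphenoxy]-5-hydroxyphenoxy}-3,5-dihydroxyphenoxy)-2,4,6-trihydroxybenzene-1,3-dicarboxylate F4; any ethyl ester that BBr3 also cleaves converges in the next operation. F4 is then saponified and decarboxylated (degassed aq. KOH, reflux, Ar; then HCl, pH 2, 60 °C) to give 15.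

## Further compounds

F1 | step 6 | ethyl 2-{3-[4-(2-ethoxy-2-oxoethoxy)-2,6-dimethoxyphenoxy]-5-methoxyphenoxy}acetate | COc1cc(OCC(=O)OCC)cc(Oc2c(OC)cc(OCC(=O)OCC)cc2OC)c1
F2 | step 6 | ethyl 6-{3-[4-(6-ethoxy-2,4,6-trioxohexyloxy)-2,6-dimethoxyphenoxy]-5-methoxyphenoxy}-3,5-dioxohexanoate | COc1cc(OCC(=O)CC(=O)CC(=O)OCC)cc(Oc2c(OC)cc(OCC(=O)CC(=O)CC(=O)OCC)cc2OC)c1
F3 | step 2 | [3-(benzyloxy)-5-methoxyphenyl]boronic acid | COc1cc(OCc2ccccc2)cc(B(O)O)c1
F4 | step 8 | diethyl 5-(4-{3-[3,5-bis(ethoxycarbonyl)-2,4,6-trihydroxyphenoxy]-5-hydroxyphenoxy}-3,5-dihydroxyphenoxy)-2,4,6-trihydroxybenzene-1,3-dicarboxylate | Oc1cc(Oc2c(O)c(C(=O)OCC)c(O)c(C(=O)OCC)c2O)cc(Oc2c(O)cc(Oc3c(O)c(C(=O)OCC)c(O)c(C(=O)OCC)c3O)cc2O)c1
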